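**Retrosynthetic overview**
- Artoflavanone is traced back to its 5-O-methyl ether. The methyl group on O5, peri to C4=O, is removed last by carbonyl-directed cleavage.
- Ring C is the only ring built. Cutting the C4–C4a aryl ketone bond (intramolecular Friedel–Crafts acylation) gives an (S)-3-aryloxy-3-arylpropanoic acid that already carries C2.
- Feature used: with OMe on both C5 and C7 and prenyl on C6, ring A has a mirror plane through O1, C8a, C6 and the prenyl CH2. The two CH carbons ortho to O1 (future C4a and C8) are therefore identical, and only the 6-prenyl chromanone can form.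
- The C2–O1 bond comes from Mitsunobu inversion of an (R)-β-hydroxy ester, made by asymmetric hydrogenation of the β-keto ester, with 3,5-dimethoxy-4-prenylphenol.
- The phenol comes from 3,5-dimethoxyphenol by silylation, lithiation between the two methoxy groups, prenylation and desilylation. Rings A and B are purchased, and ring C closes in step 7.

Key step: step 7

Remark: flavanone numbering (O1, C2, C3, C4, C4a, C5–C8, C8a; ring B primed) is used for every compound carrying the C2 centre. The (S)-diphosphine → (R)-alcohol sense in step 4 follows the empirical β-keto ester model, with the descriptor R because aryl outranks CH2CO2Et. It would be confirmed on 8 before coupling, and the antipodal ligand is equally available.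

Step 1
Reactants: 1 3,5-dimethoxyphenol
Product: 2 (3,5-dimethoxyphenoxy)triisopropylsilane
Conditions: TIPSCl (1.1 equiv), imidazole (2 equiv), DMF, rt
Reagents that add atoms: triisopropylsilyl chloride (TIPSCl), CC(C)[Si](Cl)(C(C)C)C(C)C
Why: Imidazole-promoted O-silylation of a phenol; the bulky, weakly coordinating OTIPS group withstands n-BuLi and cannot compete with the two methoxy groups as a director in step 2.

Step 2
Reactants: 2 (3,5-dimethoxyphenoxy)triisopropylsilane; 3 prenyl bromide (1-bromo-3-methylbut-2-ene)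
Product: 5 [3,5-dimethoxy-4-(3-methylbut-2-en-1-yl)phenoxy]triisopropylsilane, via aryllithium 4 (not isolated)
Conditions: n-BuLi (1.05 equiv), THF, 0 °C → rt; then 3, −78 °C → rt
Reagents that add atoms: none
Why: Directed ortho-metalation followed by SN2 alkylation; the C–H flanked by two coordinating methoxy groups is lithiated while the positions next to OTIPS are shielded, and the 2,6-dimethoxyaryllithium displaces bromide at the primary carbon of prenyl bromide.

Step 3
Reactants: 5 [3,5-dimethoxy-4-(3-methylbut-2-en-1-yl)phenoxy]triisopropylsilane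
Product: 6 3,5-dimethoxy-4-(3-methylbut-2-en-1-yl)phenol
Conditions: TBAF (1.1 equiv), AcOH (1.1 equiv), THF, 0 °C
Reagents that add atoms: none
Why: Fluoride-induced desilylation driven by Si–F bond formation; the acetic acid buffer delivers the electron-rich phenol in neutral form, and the alkene and methyl ethers are inert.

Step 4
Reactants: 7 ethyl 3-oxo-3-(3,4,5-trimethoxyphenyl)propanoate
Product: 8 ethyl (R)-3-hydroxy-3-(3,4,5-trimethoxyphenyl)propanoate
Conditions: [RuCl(p-cymene)((S)-SEGPHOS)]Cl (0.5 mol %), H2 (30 bar), EtOH, 60 °C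
Reagents that add atoms: none
Why: Noyori asymmetric hydrogenation of a β-keto ester; chelation of ketone and ester oxygens to divalent ruthenium fixes the substrate in the chiral pocket of the (S)-diphosphine, so hydride reaches one ketone face and sets the carbinol centre as R.

Step 5
Reactants: 6 3,5-dimethoxy-4-(3-methylbut-2-en-1-yl)phenol; 8 ethyl (R)-3-hydroxy-3-(3,4,5-trimethoxyphenyl)propanoate
Product: 9 ethyl (S)-3-[3,5-dimethoxy-4-(3-methylbut-2-en-1-yl)phenoxy]-3-(3,4,5-trimethoxyphenyl)propanoate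
Conditions: PPh3 (1.3 equiv), DIAD (1.3 equiv, slow addition), toluene, 0 °C → rt
Reagents that add atoms: none
Why: Mitsunobu etherification; the phenoxide, unhindered at both ortho positions, displaces the phosphonium-activated hydroxyl by SN2 with clean inversion (R → S), and the non-polar solvent, low temperature and β-ester disfavour ionisation of the benzylic centre.

Step 6
Reactants: 9 ethyl (S)-3-[3,5-dimethoxy-4-(3-methylbut-2-en-1-yl)phenoxy]-3-(3,4,5-trimethoxyphenyl)propanoate
Product: 11 (S)-3-[3,5-dimethoxy-4-(3-methylbut-2-en-1-yl)phenoxy]-3-(3,4,5-trimethoxyphenyl)propanoic acid, via lithium carboxylate 10 (not isolated)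
Conditions: LiOH·H2O (2 equiv), THF–H2O, 0 °C → rt; then cold 1 M HCl to pH 3–4
Reagents that add atoms: lithium hydroxide, [Li+].[OH-]
Why: Ester saponification (BAc2); attack of hydroxide at the unhindered ethyl ester at low temperature outruns enolisation, and the resulting carboxylate no longer supports β-elimination of the aryloxide, so C2 is untouched.

Step 7
Reactants: 11 (S)-3-[3,5-dimethoxy-4-(3-methylbut-2-en-1-yl)phenoxy]-3-(3,4,5-trimethoxyphenyl)propanoic acid
Product: 13 (S)-5,7-dimethoxy-6-(3-methylbut-2-en-1-yl)-2-(3,4,5-trimethoxyphenyl)chroman-4-one (5-O-methylartoflavanone), via acyl trifluoroacetate 12 (not isolated)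
Conditions: (CF3CO)2O (1.5 equiv), CH2Cl2, −15 → 0 °C; cold sat. aq NaHCO3 quench
Reagents that add atoms: none
Why: Trifluoroacetic anhydride turns the acid into acyl trifluoroacetate 12, whose acyl carbon is attacked by a ring A carbon ortho to O1, and loss of trifluoroacetate and of the ring proton from the Wheland intermediate forms C4–C4a. This is the classical intramolecular Friedel–Crafts acylation of 3-aryloxypropanoic acids to chroman-4-ones. Ring C (O1–C2–C3–C4–C4a–C8a) closes in a 6-exo-trig mode with the C=O outside the new ring. No stereocentre is made, and C2 keeps its S configuration because the C2–O1 bond is never broken: low temperature, non-ionising CH2Cl2, short contact time and the electron-withdrawing acyl group β to C2 disfavour ionisation or elimination at the benzylic ether. Regiochemistry needs no control because the mirror plane of ring A makes both ortho carbons the same, while selectivity over C2′ of ring B rests on the attacking ring A carbon being ortho/para to three oxygens and on six-membered closure being faster than the strained five-membered alternative. The prenyl alkene should survive because acylation of a phloroglucinol-type ring at or below 0 °C is much faster than addition of CF3CO2H to a trisubstituted alkene, and both flanking oxygens are methylated and cannot cyclise onto it.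

Step 8
Reactants: 13 (S)-5,7-dimethoxy-6-(3-methylbut-2-en-1-yl)-2-(3,4,5-trimethoxyphenyl)chroman-4-one
Product: 15 artoflavanone [(S)-5-hydroxy-7-methoxy-6-(3-methylbut-2-en-1-yl)-2-(3,4,5-trimethoxyphenyl)chroman-4-one], via dichloroboron chelate 14 (not isolated)
Conditions: BCl3 (1.0 M in CH2Cl2, 1.5 equiv), CH2Cl2, −78 → −20 °C; then cold sat. aq NaHCO3
Reagents that add atoms: none
Why: Chelation-controlled aryl methyl ether cleavage; BCl3 binds the basic C4=O, reaches only the peri O5 (also twisted out of plane by its two ortho neighbours) to form a six-membered chelate, chloride removes that methyl group by SN2, and the 7-OMe, ring B ethers, alkene and C2 are left alone at low temperature.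

**Compound list**
1 | 3,5-dimethoxyphenol | COc1cc(O)cc(OC)c1 | starting material
2 | (3,5-dimethoxyphenoxy)triisopropylsilane | COc1cc(O[Si](C(C)C)(C(C)C)C(C)C)cc(OC)c1 | intermediate
3 | prenyl bromide (1-bromo-3-methylbut-2-ene) | CC(C)=CCBr | starting material
4 | [2,6-dimethoxy-4-(triisopropylsilyloxy)phenyl]lithium | COc1cc(O[Si](C(C)C)(C(C)C)C(C)C)cc(OC)c1[Li] | intermediate
5 | [3,5-dimethoxy-4-(3-methylbut-2-en-1-yl)phenoxy]triisopropylsilane | COc1cc(O[Si](C(C)C)(C(C)C)C(C)C)cc(OC)c1CC=C(C)C | intermediate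
6 | 3,5-dimethoxy-4-(3-methylbut-2-en-1-yl)phenol | COc1cc(O)cc(OC)c1CC=C(C)C | intermediate
7 | ethyl 3-oxo-3-(3,4,5-trimethoxyphenyl)propanoate | CCOC(=O)CC(=O)c1cc(OC)c(OC)c(OC)c1 | starting material
8 | ethyl (R)-3-hydroxy-3-(3,4,5-trimethoxyphenyl)propanoate | CCOC(=O)C[C@@H](O)c1cc(OC)c(OC)c(OC)c1 | intermediate
9 | ethyl (S)-3-[3,5-dimethoxy-4-(3-methylbut-2-en-1-yl)phenoxy]-3-(3,4,5-trimethoxyphenyl)propanoate | CCOC(=O)C[C@@H](c1cc(OC)c(OC)c(OC)c1)Oc1cc(OC)c(CC=C(C)C)c(OC)c1 | intermediate
10 | lithium (S)-3-[3,5-dimethoxy-4-(3-methylbut-2-en-1-yl)phenoxy]-3-(3,4,5-trimethoxyphenyl)propanoate | [Li+].[O-]C(=O)C[C@@H](c1cc(OC)c(OC)c(OC)c1)Oc1cc(OC)c(CC=C(C)C)c(OC)c1 | intermediate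
11 | (S)-3-[3,5-dimethoxy-4-(3-methylbut-2-en-1-yl)phenoxy]-3-(3,4,5-trimethoxyphenyl)propanoic acid | OC(=O)C[C@@H](c1cc(OC)c(OC)c(OC)c1)Oc1cc(OC)c(CC=C(C)C)c(OC)c1 | intermediate
12 | mixed anhydride of acid 11 and trifluoroacetic acid, (S) | FC(F)(F)C(=O)OC(=O)C[C@@H](c1cc(OC)c(OC)c(OC)c1)Oc1cc(OC)c(CC=C(C)C)c(OC)c1 | intermediate
13 | (S)-5,7-dimethoxy-6-(3-methylbut-2-en-1-yl)-2-(3,4,5-trimethoxyphenyl)chroman-4-one (5-O-methylartoflavanone) | COc1cc2c(c(OC)c1CC=C(C)C)C(=O)C[C@@H](c1cc(OC)c(OC)c(OC)c1)O2 | intermediate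
14 | (S)-5-(dichloroboryloxy)-7-methoxy-6-(3-methylbut-2-en-1-yl)-2-(3,4,5-trimethoxyphenyl)chroman-4-one, boron coordinated to C4=O | COc1cc2c(c(OB(Cl)Cl)c1CC=C(C)C)C(=O)C[C@@H](c1cc(OC)c(OC)c(OC)c1)O2 | intermediate
15 | artoflavanone, (S)-5-hydroxy-7-methoxy-6-(3-methylbut-2-en-1-yl)-2-(3,4,5-trimethoxyphenyl)chroman-4-one | COc1cc2c(c(O)c1CC=C(C)C)C(=O)C[C@@H](c1cc(OC)c(OC)c(OC)c1)O2 | target

**Total step count:** 8. **Longest linear sequence:** 7 (steps 1, 2, 3, 5, 6, 7, 8). Step 4 is the one-step side branch.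

**Steps most likely to fail**

1. Step 7 (ring closure).
   - Risk: the trifluoroacetic acid released on activation may add to the prenyl double bond or ionise the benzylic C2–O1 bond, with erosion of enantiopurity or β-elimination of the aryloxy group. Closure onto ring B may also compete.
   - Fallback: an acid-free, position-defined anionic closure (Parham-type cyclisation) that sets out from 6 and 8 and comes back at 13.
   - Phenol 6 is mono-iodinated at one of its two equivalent ortho carbons (I2, 1.0 equiv, NaHCO3, THF–H2O, 0 °C) to give 2-iodo-3,5-dimethoxy-4-(3-methylbut-2-en-1-yl)phenol F1.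
   - Hydroxy ester 8 is converted with MeNH(OMe)·HCl and i-PrMgCl (THF, −20 °C) into (R)-3-hydroxy-N-methoxy-N-methyl-3-(3,4,5-trimethoxyphenyl)propanamide F2.
   - Mitsunobu coupling of the two (PPh3, DIAD, toluene, 0 °C) with inversion gives (S)-3-[2-iodo-3,5-dimethoxy-4-(3-methylbut-2-en-1-yl)phenoxy]-N-methoxy-N-methyl-3-(3,4,5-trimethoxyphenyl)propanamide F3.
   - Iodine–lithium exchange (n-BuLi, THF, −78 °C) is followed by immediate attack of the aryl anion on the Weinreb amide. This forms C4–C4a and, after quench, delivers 13.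

2. Step 5 (Mitsunobu coupling).
   - Risk: the acidic C–H next to the ester may allow β-elimination of the activated hydroxyl group. Partial ionisation of the electron-rich benzylic centre may erode the inversion.
   - Fallback: the ester is removed before the coupling and the acid oxidation level is restored afterwards. The sequence sets out from 8 (with 6) and comes back at 11.
   - Ester 8 is reduced (LiBH4, THF–MeOH, 0 °C → rt) to (R)-1-(3,4,5-trimethoxyphenyl)propane-1,3-diol F4.
   - The primary hydroxyl is silylated selectively (TBSCl, imidazole, CH2Cl2, 0 °C) to give (R)-3-(tert-butyldimethylsilyloxy)-1-(3,4,5-trimethoxyphenyl)propan-1-ol F5.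
   - Mitsunobu reaction with 6 gives the (S)-configured aryl ether tert-butyl{(S)-3-[3,5-dimethoxy-4-(3-methylbut-2-en-1-yl)phenoxy]-3-(3,4,5-trimethoxyphenyl)propoxy}dimethylsilane F6.
   - TBAF liberates (S)-3-[3,5-dimethoxy-4-(3-methylbut-2-en-1-yl)phenoxy]-3-(3,4,5-trimethoxyphenyl)propan-1-ol F7.
   - TEMPO (cat.)/PhI(OAc)2 in MeCN–H2O oxidises the primary alcohol to acid 11.

3. Step 8 (5-O-demethylation).
   - Risk: HCl accompanying the boron halide may add to the trisubstituted alkene, or the liberated 5-OH may cyclise onto it.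
   - Fallback: the side chain is carried as the much less acid-sensitive allyl group and converted to prenyl at the very end. The sequence sets out from 2 (through aryllithium 4) and comes back at 15.
   - Aryllithium 4 is quenched with allyl bromide to give (4-allyl-3,5-dimethoxyphenoxy)triisopropylsilane F8, and TBAF/AcOH gives 4-allyl-3,5-dimethoxyphenol F9.
   - Mitsunobu coupling with 8 gives ethyl (S)-3-(4-allyl-3,5-dimethoxyphenoxy)-3-(3,4,5-trimethoxyphenyl)propanoate F10.
   - LiOH gives (S)-3-(4-allyl-3,5-dimethoxyphenoxy)-3-(3,4,5-trimethoxyphenyl)propanoic acid F11.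
   - (CF3CO)2O closes ring C to (S)-6-allyl-5,7-dimethoxy-2-(3,4,5-trimethoxyphenyl)chroman-4-one F12.
   - BCl3 then gives (S)-6-allyl-5-hydroxy-7-methoxy-2-(3,4,5-trimethoxyphenyl)chroman-4-one F13.
   - Olefin cross-metathesis with excess 2-methyl-2-butene converts allyl into prenyl and delivers 15. The catalyst is the second-generation Grubbs catalyst RuCl2(=CHPh)(PCy3)(H2IMes), in CH2Cl2 at 40 °C.

**Further compounds**
F1 | step 7 | 2-iodo-3,5-dimethoxy-4-(3-methylbut-2-en-1-yl)phenol | COc1cc(O)c(I)c(OC)c1CC=C(C)C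
F2 | step 7 | (R)-3-hydroxy-N-methoxy-N-methyl-3-(3,4,5-trimethoxyphenyl)propanamide | CON(C)C(=O)C[C@@H](O)c1cc(OC)c(OC)c(OC)c1
F3 | step 7 | (S)-3-[2-iodo-3,5-dimethoxy-4-(3-methylbut-2-en-1-yl)phenoxy]-N-methoxy-N-methyl-3-(3,4,5-trimethoxyphenyl)propanamide | CON(C)C(=O)C[C@@H](c1cc(OC)c(OC)c(OC)c1)Oc1cc(OC)c(CC=C(C)C)c(OC)c1I
F4 | step 5 | (R)-1-(3,4,5-trimethoxyphenyl)propane-1,3-diol | OCC[C@@H](O)c1cc(OC)c(OC)c(OC)c1
F5 | step 5 | (R)-3-(tert-butyldimethylsilyloxy)-1-(3,4,5-trimethoxyphenyl)propan-1-ol | CC(C)(C)[Si](C)(C)OCC[C@@H](O)c1cc(OC)c(OC)c(OC)c1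
F6 | step 5 | tert-butyl{(S)-3-[3,5-dimethoxy-4-(3-methylbut-2-en-1-yl)phenoxy]-3-(3,4,5-trimethoxyphenyl)propoxy}dimethylsilane | CC(C)(C)[Si](C)(C)OCC[C@@H](c1cc(OC)c(OC)c(OC)c1)Oc1cc(OC)c(CC=C(C)C)c(OC)c1
F7 | step 5 | (S)-3-[3,5-dimethoxy-4-(3-methylbut-2-en-1-yl)phenoxy]-3-(3,4,5-trimethoxyphenyl)propan-1-ol | OCC[C@@H](c1cc(OC)c(OC)c(OC)c1)Oc1cc(OC)c(CC=C(C)C)c(OC)c1
F8 | step 8 | (4-allyl-3,5-dimethoxyphenoxy)triisopropylsilane | COc1cc(O[Si](C(C)C)(C(C)C)C(C)C)cc(OC)c1CC=C
F9 | step 8 | 4-allyl-3,5-dimethoxyphenol | COc1cc(O)cc(OC)c1CC=C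
F10 | step 8 | ethyl (S)-3-(4-allyl-3,5-dimethoxyphenoxy)-3-(3,4,5-trimethoxyphenyl)propanoate | CCOC(=O)C[C@@H](c1cc(OC)c(OC)c(OC)c1)Oc1cc(OC)c(CC=C)c(OC)c1
F11 | step 8 | (S)-3-(4-allyl-3,5-dimethoxyphenoxy)-3-(3,4,5-trimethoxyphenyl)propanoic acid | OC(=O)C[C@@H](c1cc(OC)c(OC)c(OC)c1)Oc1cc(OC)c(CC=C)c(OC)c1
F12 | step 8 | (S)-6-allyl-5,7-dimethoxy-2-(3,4,5-trimethoxyphenyl)chroman-4-one | COc1cc2c(c(OC)c1CC=C)C(=O)C[C@@H](c1cc(OC)c(OC)c(OC)c1)O2
F13 | step 8 | (S)-6-allyl-5-hydroxy-7-methoxy-2-(3,4,5-trimethoxyphenyl)chroman-4-one | COc1cc2c(c(O)c1CC=C)C(=O)C[C@@H](c1cc(OC)c(OC)c(OC)c1)O2
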